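**Plan**

- Labels: ring C1 (CMe2), C2 (C=O), C3, C4, C5 (C(OH)Me), C6 (CH); chain C7–C8–C9(Me)(OH)–C10–C11–O–coumarin.
- Retrosynthetic cuts, in order: the C11–O aryl ether; the ring bond C4–C5; the cyclopropane that masks C2–C3–C4 (back to a C2 ester); the C1–C6 bond ([3,3] shift); the C5=C6 alkene (Wittig); the linalool alkene.
- Forward: (R)-linalool supplies C6–C11, a keto ylide adds C5 and an isobutyrate adds C1/C2. The whole chain is in place before the only carbocycle closes, and the coumarin is joined last.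
- Enabling feature: the C2 ketone and the C5 tertiary carbinol are 1,4-related through C3–C4. That is the pattern left when a C2–C3–C4 ketone homoenolate (a cyclopropanol on C2) adds to a C5 methyl ketone; quaternary C1 leaves C2 enolisable on one side only.
- Stereochemistry: C9 from (R)-linalool; C6 by chirality transfer in the Ireland–Claisen step from a carbinol set by Corey–Bakshi–Shibata reduction; C5 from C6 in the chair-like ring closure.

Key step: step 11

Remark: the stabilised ylide 7 and (R)-(−)-linalool of high enantiomeric purity are taken as purchasable, and 18 is drawn as the open hydroxy ketone although it may rest partly as its five-membered cyclic hemiketal.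

**Route**

Step 1
Reactants: 1 (R)-linalool
Product: 3 (3R)-3,7-dimethyloct-6-ene-1,3-diol, via B-alkyl-9-BBN adduct 2 (not isolated)
Conditions: 9-BBN (2.2 equiv), THF, 0 °C → rt; then NaOH, H2O2, 0 °C → rt
Reagents that add atoms: hydrogen peroxide, OO
Why: Hydroboration–oxidation, in which the bulky 9-BBN should add to the monosubstituted vinyl group far faster than to the trisubstituted alkene and place boron on the terminal carbon, so that oxidation gives the primary C11 alcohol without touching C9.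

Step 2
Reactants: 3 (3R)-3,7-dimethyloct-6-ene-1,3-diol
Product: 4 (4R)-2,2,4-trimethyl-4-(4-methylpent-3-en-1-yl)-1,3-dioxane
Conditions: 2,2-dimethoxypropane, PPTS (cat.), CH2Cl2, rt
Reagents that add atoms: 2,2-dimethoxypropane, COC(C)(C)OC
Why: Acid-catalysed transketalisation (acetonide formation) ties the primary and the tertiary hydroxyl into a 1,3-dioxane that should be inert to the bases, organometallic reagents and ozone used later.

Step 3
Reactants: 4 (4R)-2,2,4-trimethyl-4-(4-methylpent-3-en-1-yl)-1,3-dioxane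
Product: 6 3-[(4R)-2,2,4-trimethyl-1,3-dioxan-4-yl]propanal, via ozonide 5 (not isolated)
Conditions: O3, CH2Cl2, −78 °C; then Me2S, −78 °C → rt
Reagents that add atoms: ozone, [O-][O+]=O
Why: Ozonolysis with reductive work-up cleaves the only alkene to the C6 aldehyde under neutral conditions that spare the acetonide.

Step 4
Reactants: 6 3-[(4R)-2,2,4-trimethyl-1,3-dioxan-4-yl]propanal; 7 3-(triphenylphosphoranylidene)butan-2-one
Product: 8 (3E)-3-methyl-6-[(4R)-2,2,4-trimethyl-1,3-dioxan-4-yl]hex-3-en-2-one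
Conditions: toluene, 100 °C
Reagents that add atoms: 3-(triphenylphosphoranylidene)butan-2-one (7), CC(=O)C(C)=P(c1ccccc1)(c1ccccc1)c1ccccc1
Why: Wittig olefination with a stabilised keto ylide should give the (E)-trisubstituted enone, the ylide carbon becoming C5 and already carrying its methyl group.

Step 5
Reactants: 8 (3E)-3-methyl-6-[(4R)-2,2,4-trimethyl-1,3-dioxan-4-yl]hex-3-en-2-one
Product: 9 (2R,3E)-3-methyl-6-[(4R)-2,2,4-trimethyl-1,3-dioxan-4-yl]hex-3-en-2-ol
Conditions: (S)-2-methyl-CBS-oxazaborolidine (20 mol %), catecholborane, toluene, −78 °C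
Reagents that add atoms: none
Why: Corey–Bakshi–Shibata reduction, in which the α-branched alkenyl group acts as the large substituent, so the (S)-oxazaborolidine should deliver hydride to give the (R)-carbinol under catalyst control, with 1,2-reduction favoured by catecholborane at low temperature.

Step 6
Reactants: 9 (2R,3E)-3-methyl-6-[(4R)-2,2,4-trimethyl-1,3-dioxan-4-yl]hex-3-en-2-ol; 10 isobutyryl chloride
Product: 11 (2R,3E)-3-methyl-6-[(4R)-2,2,4-trimethyl-1,3-dioxan-4-yl]hex-3-en-2-yl 2-methylpropanoate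
Conditions: Et3N, DMAP (cat.), CH2Cl2, 0 °C → rt
Reagents that add atoms: isobutyryl chloride (10), CC(C)C(Cl)=O
Why: DMAP-catalysed acylation of the secondary allylic alcohol leaves the C–O bond untouched, so the carbinol configuration is retained.

Step 7
Reactants: 11 (2R,3E)-3-methyl-6-[(4R)-2,2,4-trimethyl-1,3-dioxan-4-yl]hex-3-en-2-yl 2-methylpropanoate
Product: 14 (3S)-3-[(2E)-but-2-en-2-yl]-2,2-dimethyl-5-[(4R)-2,2,4-trimethyl-1,3-dioxan-4-yl]pentanoic acid, via silyl ketene acetal 12 (not isolated), via trimethylsilyl ester 13 (not isolated)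
Conditions: LDA, THF, −78 °C; TMSCl/Et3N, −78 °C → 60 °C; then H2O, citric acid to pH 4–5
Reagents that add atoms: none
Why: Ireland–Claisen rearrangement, in which the silyl ketene acetal shifts suprafacially with the carbinol methyl pseudo-equatorial, so the C1–C6 bond forms on one face of the (E)-alkene and the (R)-carbinol configuration is transferred to C6, the symmetrical CMe2 terminus making chair and boat pathways converge on the same product.

Step 8
Reactants: 14 (3S)-3-[(2E)-but-2-en-2-yl]-2,2-dimethyl-5-[(4R)-2,2,4-trimethyl-1,3-dioxan-4-yl]pentanoic acid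
Product: 15 methyl (3S)-3-[(2E)-but-2-en-2-yl]-2,2-dimethyl-5-[(4R)-2,2,4-trimethyl-1,3-dioxan-4-yl]pentanoate
Conditions: MeI, K2CO3, DMF, rt
Reagents that add atoms: iodomethane, CI
Why: Carboxylate O-alkylation (SN2 on iodomethane) is insensitive to the neopentyl-type hindrance that would slow a Fischer esterification, and it avoids acid.

Step 9
Reactants: 15 methyl (3S)-3-[(2E)-but-2-en-2-yl]-2,2-dimethyl-5-[(4R)-2,2,4-trimethyl-1,3-dioxan-4-yl]pentanoate
Product: 16 1-[(3S,4E)-2,4-dimethyl-3-{2-[(4R)-2,2,4-trimethyl-1,3-dioxan-4-yl]ethyl}hex-4-en-2-yl]cyclopropan-1-ol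
Conditions: EtMgBr (4 equiv), Ti(OiPr)4 (1 equiv), THF, 0 °C → rt; then aq. NH4Cl
Reagents that add atoms: ethylmagnesium bromide, CC[Mg]Br
Why: Kulinkovich cyclopropanation, in which the titanacyclopropane formed from EtMgBr and Ti(OiPr)4 acts as a 1,2-dicarbanion toward the ester and gives the cyclopropanol that masks C2–C3–C4, the trisubstituted alkene being too hindered for ligand exchange.

Step 10
Reactants: 16 1-[(3S,4E)-2,4-dimethyl-3-{2-[(4R)-2,2,4-trimethyl-1,3-dioxan-4-yl]ethyl}hex-4-en-2-yl]cyclopropan-1-ol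
Product: 18 (3R)-4-(1-hydroxycyclopropyl)-4-methyl-3-{2-[(4R)-2,2,4-trimethyl-1,3-dioxan-4-yl]ethyl}pentan-2-one, via ozonide 17 (not isolated)
Conditions: O3, CH2Cl2, −78 °C, stopped at the first excess of ozone; then PPh3, −78 °C → rt
Reagents that add atoms: ozone, [O-][O+]=O
Why: Ozonolysis, in which ozone should attack the electron-rich trisubstituted π bond far faster than any σ bond and, because the alkene carbon on C6 already bears a methyl group, cleavage gives the C5 acetyl group directly under a neutral work-up that should leave C6 unepimerised.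

Step 11
Reactants: 18 (3R)-4-(1-hydroxycyclopropyl)-4-methyl-3-{2-[(4R)-2,2,4-trimethyl-1,3-dioxan-4-yl]ethyl}pentan-2-one
Product: 21 (3R,4S)-4-hydroxy-2,2,4-trimethyl-3-{2-[(4R)-2,2,4-trimethyl-1,3-dioxan-4-yl]ethyl}cyclohexan-1-one, via ethylzinc cyclopropoxide 19 (not isolated), via zinc homoenolate 20 (not isolated)
Conditions: Et2Zn (1.5 equiv), toluene (dilute), 0 → 60 °C; then pH 7 buffer
Reagents that add atoms: none
Why: Proposed new method: Et2Zn should deprotonate the cyclopropanol to the ethylzinc cyclopropoxide 19, whose strained C2–C4 bond opens to the C-zincated ketone 20, and the C4–Zn bond should then add to the C5 ketone in the same molecule, the tertiary zinc alkoxide being the sink of otherwise reversible equilibria. The closest known reaction types are the Et2Zn-mediated opening of cyclopropanols to zinc homoenolates with their intermolecular additions to carbonyl and conjugate acceptors, and Barbier-type intramolecular organozinc additions; a ring-closing 1,2-addition of such a homoenolate to a ketone has not been shown. The cyclohexane closes in a 6-exo-trig mode, C4 attacking the C5 carbonyl carbon with the C=O bond outside the ring. The new C5 stereocentre is controlled by C6: in the chair-like transition state the C7 chain is equatorial and the acetyl methyl must avoid the syn-axial C1 methyl, so the carbonyl oxygen is axial and ends cis to C7. The step needs attack through C4 rather than aldol attack through C3 of an enolised homoenolate (which would give a five-membered ring) and no epimerisation at C6; amine-free conditions in a non-coordinating solvent disfavour enolisation, quaternary C1 blocks the other side of C2, and the gem-dimethyl group folds the chain toward closure (Thorpe–Ingold effect).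

Step 12
Reactants: 21 (3R,4S)-4-hydroxy-2,2,4-trimethyl-3-{2-[(4R)-2,2,4-trimethyl-1,3-dioxan-4-yl]ethyl}cyclohexan-1-one
Product: 22 (3R,4S)-3-[(3R)-3,5-dihydroxy-3-methylpentyl]-4-hydroxy-2,2,4-trimethylcyclohexan-1-one
Conditions: AcOH–H2O–THF, 40 °C
Reagents that add atoms: none
Why: Acid-catalysed acetal hydrolysis, in which the tetrasubstituted dioxane is strained by a syn-axial methyl contact and should open in warm aqueous acetic acid, mild enough to spare the two tertiary alcohols.

Step 13
Reactants: 22 (3R,4S)-3-[(3R)-3,5-dihydroxy-3-methylpentyl]-4-hydroxy-2,2,4-trimethylcyclohexan-1-one; 23 umbelliferone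
Product: 24 7-{[(3R)-3-hydroxy-5-[(1R,6S)-6-hydroxy-2,2,6-trimethyl-3-oxocyclohexyl]-3-methylpentyl]oxy}-2H-chromen-2-one
Conditions: PPh3, DIAD, THF, 0 °C → rt
Reagents that add atoms: umbelliferone (23), Oc1ccc2ccc(=O)oc2c1
Why: Mitsunobu etherification, in which only the primary C11 hydroxyl can form the reactive alkoxyphosphonium ion that the acidic 7-hydroxycoumarin displaces by SN2, the two tertiary alcohols staying untouched.

**Compound list**

1 | (R)-linalool, (3R)-3,7-dimethylocta-1,6-dien-3-ol | C=C[C@](C)(O)CCC=C(C)C | starting material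
2 | B-alkyl-9-BBN adduct, 9-[(3S)-3-hydroxy-3,7-dimethyloct-6-en-1-yl]-9-borabicyclo[3.3.1]nonane | CC(C)=CCC[C@@](C)(O)CCB1C2CCCC1CCC2 | intermediate
3 | (3R)-3,7-dimethyloct-6-ene-1,3-diol | OCC[C@](C)(O)CCC=C(C)C | intermediate
4 | (4R)-2,2,4-trimethyl-4-(4-methylpent-3-en-1-yl)-1,3-dioxane | CC(C)=CCC[C@]1(C)CCOC(C)(C)O1 | intermediate
5 | ozonide of 4, 3,3-dimethyl-5-{2-[(4R)-2,2,4-trimethyl-1,3-dioxan-4-yl]ethyl}-1,2,4-trioxolane (epimers at the ring carbon) | CC1(C)OOC(CC[C@]2(C)CCOC(C)(C)O2)O1 | intermediate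
6 | 3-[(4R)-2,2,4-trimethyl-1,3-dioxan-4-yl]propanal | O=CCC[C@]1(C)CCOC(C)(C)O1 | intermediate
7 | 3-(triphenylphosphoranylidene)butan-2-one | CC(=O)C(C)=P(c1ccccc1)(c1ccccc1)c1ccccc1 | starting material
8 | (3E)-3-methyl-6-[(4R)-2,2,4-trimethyl-1,3-dioxan-4-yl]hex-3-en-2-one | CC(=O)/C(C)=C/CC[C@]1(C)CCOC(C)(C)O1 | intermediate
9 | (2R,3E)-3-methyl-6-[(4R)-2,2,4-trimethyl-1,3-dioxan-4-yl]hex-3-en-2-ol | C[C@@H](O)/C(C)=C/CC[C@]1(C)CCOC(C)(C)O1 | intermediate
10 | isobutyryl chloride | CC(C)C(Cl)=O | starting material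
11 | (2R,3E)-3-methyl-6-[(4R)-2,2,4-trimethyl-1,3-dioxan-4-yl]hex-3-en-2-yl 2-methylpropanoate | CC(C)C(=O)O[C@H](C)/C(C)=C/CC[C@]1(C)CCOC(C)(C)O1 | intermediate
12 | silyl ketene acetal of 11, trimethyl[(2-methyl-1-{[(2R,3E)-3-methyl-6-[(4R)-2,2,4-trimethyl-1,3-dioxan-4-yl]hex-3-en-2-yl]oxy}prop-1-en-1-yl)oxy]silane | CC(C)=C(O[Si](C)(C)C)O[C@H](C)/C(C)=C/CC[C@]1(C)CCOC(C)(C)O1 | intermediate
13 | trimethylsilyl (3S)-3-[(2E)-but-2-en-2-yl]-2,2-dimethyl-5-[(4R)-2,2,4-trimethyl-1,3-dioxan-4-yl]pentanoate | C/C=C(\C)[C@H](CC[C@]1(C)CCOC(C)(C)O1)C(C)(C)C(=O)O[Si](C)(C)C | intermediate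
14 | (3S)-3-[(2E)-but-2-en-2-yl]-2,2-dimethyl-5-[(4R)-2,2,4-trimethyl-1,3-dioxan-4-yl]pentanoic acid | C/C=C(\C)[C@H](CC[C@]1(C)CCOC(C)(C)O1)C(C)(C)C(=O)O | intermediate
15 | methyl (3S)-3-[(2E)-but-2-en-2-yl]-2,2-dimethyl-5-[(4R)-2,2,4-trimethyl-1,3-dioxan-4-yl]pentanoate | C/C=C(\C)[C@H](CC[C@]1(C)CCOC(C)(C)O1)C(C)(C)C(=O)OC | intermediate
16 | 1-[(3S,4E)-2,4-dimethyl-3-{2-[(4R)-2,2,4-trimethyl-1,3-dioxan-4-yl]ethyl}hex-4-en-2-yl]cyclopropan-1-ol | C/C=C(\C)[C@H](CC[C@]1(C)CCOC(C)(C)O1)C(C)(C)C2(O)CC2 | intermediate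
17 | ozonide of 16, 1,2,4-trioxolane carrying a methyl on each ring carbon and the C6 residue on one of them (epimers at the ring carbons) | CC1OOC(C)(O1)[C@H](CC[C@]2(C)CCOC(C)(C)O2)C(C)(C)C3(O)CC3 | intermediate
18 | (3R)-4-(1-hydroxycyclopropyl)-4-methyl-3-{2-[(4R)-2,2,4-trimethyl-1,3-dioxan-4-yl]ethyl}pentan-2-one | CC(=O)[C@H](CC[C@]1(C)CCOC(C)(C)O1)C(C)(C)C2(O)CC2 | intermediate
19 | ethylzinc cyclopropoxide of 18 | CC(=O)[C@H](CC[C@]1(C)CCOC(C)(C)O1)C(C)(C)C2(O[Zn]CC)CC2 | intermediate
20 | zinc homoenolate, ethyl[(5R)-4,4-dimethyl-3,6-dioxo-5-{2-[(4R)-2,2,4-trimethyl-1,3-dioxan-4-yl]ethyl}heptyl]zinc | CC(=O)[C@H](CC[C@]1(C)CCOC(C)(C)O1)C(C)(C)C(=O)CC[Zn]CC | intermediate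
21 | (3R,4S)-4-hydroxy-2,2,4-trimethyl-3-{2-[(4R)-2,2,4-trimethyl-1,3-dioxan-4-yl]ethyl}cyclohexan-1-one | CC1(C)C(=O)CC[C@](C)(O)[C@@H]1CC[C@]2(C)CCOC(C)(C)O2 | intermediate
22 | (3R,4S)-3-[(3R)-3,5-dihydroxy-3-methylpentyl]-4-hydroxy-2,2,4-trimethylcyclohexan-1-one | CC1(C)C(=O)CC[C@](C)(O)[C@@H]1CC[C@@](C)(O)CCO | intermediate
23 | umbelliferone, 7-hydroxy-2H-chromen-2-one | Oc1ccc2ccc(=O)oc2c1 | starting material
24 | 7-{[(3R)-3-hydroxy-5-[(1R,6S)-6-hydroxy-2,2,6-trimethyl-3-oxocyclohexyl]-3-methylpentyl]oxy}-2H-chromen-2-one | CC1(C)C(=O)CC[C@](C)(O)[C@@H]1CC[C@@](C)(O)CCOc1ccc2ccc(=O)oc2c1 | target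

**Step count and risks**

Total step count: 13. Longest linear sequence: 13 steps, from 1 to 24; compounds 7, 10 and 23 are used as purchased.

Steps most likely to fail:

Step 11. The C4–Zn bond may prove too unreactive toward the hindered C5 ketone. The homoenolate could then enolise toward C3 and close a five-membered ring by aldol addition, be protonated to the open ethyl ketone, or let C6 epimerise under the basic zinc alkoxide.

Step 9. The ester carbonyl sits next to quaternary C1 and may insert too slowly into the titanacyclopropane, so that ester is recovered or reduced instead of cyclopropanated. The fallback sets out from 14 and bypasses steps 8 and 9. Excess MeLi in Et2O at 0 °C would convert the acid into the methyl ketone F1. LDA and TMSCl in THF at −78 °C would give the silyl enol ether F2, the ketone being enolisable on one side only. Simmons–Smith cyclopropanation with Et2Zn and CH2I2 in CH2Cl2 at 0 °C would give the silyloxycyclopropane F3; the electron-rich enol ether should react ahead of the hindered trisubstituted alkene. K2CO3 in MeOH would remove the silyl group and bring the route back at 16.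

Step 10. Ozone or the peroxidic intermediates may open the electron-rich cyclopropanol oxidatively in competition with alkene cleavage. The fallback sets out from 16. TESOTf and 2,6-lutidine in CH2Cl2 at −78 °C would give the triethylsilyl ether F4, which has no free cyclopropanol hydroxyl. Ozonolysis with PPh3 work-up would give the silyl-protected methyl ketone F5. TBAF buffered with AcOH in THF at 0 °C would free the cyclopropanol and bring the route back at 18.

**Further compounds**

F1 | step 9 | (4S,5E)-3,3,5-trimethyl-4-{2-[(4R)-2,2,4-trimethyl-1,3-dioxan-4-yl]ethyl}hept-5-en-2-one | C/C=C(\C)[C@H](CC[C@]1(C)CCOC(C)(C)O1)C(C)(C)C(C)=O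
F2 | step 9 | trimethyl{[(4S,5E)-3,3,5-trimethyl-4-{2-[(4R)-2,2,4-trimethyl-1,3-dioxan-4-yl]ethyl}hepta-1,5-dien-2-yl]oxy}silane | C/C=C(\C)[C@H](CC[C@]1(C)CCOC(C)(C)O1)C(C)(C)C(=C)O[Si](C)(C)C
F3 | step 9 | trimethyl({1-[(3S,4E)-2,4-dimethyl-3-{2-[(4R)-2,2,4-trimethyl-1,3-dioxan-4-yl]ethyl}hex-4-en-2-yl]cyclopropyl}oxy)silane | C/C=C(\C)[C@H](CC[C@]1(C)CCOC(C)(C)O1)C(C)(C)C2(O[Si](C)(C)C)CC2
F4 | step 10 | triethyl({1-[(3S,4E)-2,4-dimethyl-3-{2-[(4R)-2,2,4-trimethyl-1,3-dioxan-4-yl]ethyl}hex-4-en-2-yl]cyclopropyl}oxy)silane | C/C=C(\C)[C@H](CC[C@]1(C)CCOC(C)(C)O1)C(C)(C)C2(O[Si](CC)(CC)CC)CC2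
F5 | step 10 | (3R)-4-methyl-4-[1-(triethylsilyloxy)cyclopropyl]-3-{2-[(4R)-2,2,4-trimethyl-1,3-dioxan-4-yl]ethyl}pentan-2-one | CC(=O)[C@H](CC[C@]1(C)CCOC(C)(C)O1)C(C)(C)C2(O[Si](CC)(CC)CC)CC2
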